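Every catalyst charged stands at any moment as free catalyst, catalyst intermediate A, catalyst intermediate B or spent catalyst, and together they make up the charge.

| flask | substrate | free catalyst | time |
|---|---|---|---|
| beta | 0.80 M | 8.0 mM | 10 h |
| alpha | 1.2 M | 8.0 mM | 10 h |
| zeta | 2.0 M | 8.0 mM | 10 h |
| gamma | 2.5 M | 8.0 mM | 10 h |

    substrate + free catalyst → catalyst intermediate A (k1 = 49 M⁻¹ h⁻¹)
    catalyst intermediate A → catalyst intermediate B (k2 = 13 h⁻¹)
    catalyst intermediate B → free catalyst + target (k3 = 95 h⁻¹)
    substrate + target → side product (k4 = 0.075 M⁻¹ h⁻¹)
    2 free catalyst → spent catalyst (k5 = 63 M⁻¹ h⁻¹)

- in percentages every species weighs as the substrate in it: one side product counts as two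
- where a step has two of a species, its rate is k times that concentration squared, and two are used at each turn
- "hardly changes" means that all values lie within two and a half points (for a concentration: within two and a half percent of the largest)
- run time (beta): 10 h

- [target] at the end for beta, alpha, zeta, gamma, in this order
- the course of these numbers from the first flask to the last (hardly changes / falls, then rises / falls all the way / rises all the way / rises, then falls)

In beta, catalyst intermediate A has a half-life of 0.053 h by step 2 alone, far shorter than the 1.8 h of substrate by step 1 alone with the other concentrations held at their charge. So I take both intermediates at steady state: each is made as fast as it goes. Let S be substrate, and C the live catalyst, meaning free catalyst plus both intermediates. Then: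

C / free catalyst = g = 1 + w·S

w = 49 M⁻¹ h⁻¹ × (0.0769 h + 0.0105 h) = 4.29 M⁻¹

I call w the parking coefficient, the catalyst held in the round per free catalyst and per molar substrate. I call g the parking factor.

The landmarks of the target curve follow from g. The slope, once the intermediates stand steady, is k·S·C/g, with k = 49 M⁻¹ h⁻¹. C halves in g²/(2·k′·C), with k′ = 63 M⁻¹ h⁻¹ and g held at its charge value. Target stops gaining where making meets loss to side product. S cancels there, so the level is k·C/(k″·g), with k″ = 0.075 M⁻¹ h⁻¹, and I put C and g at their charge values.

beta: g = 4.43, slope 0.0708 M h⁻¹, catalyst half-life 19.5 h, level 1.18 M

gamma: g = 11.7, slope 0.0837 M h⁻¹, catalyst half-life 136 h, level 0.446 M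

In beta the level lies above the charge, and the reckoned catalyst half-life is shorter than gamma's. In gamma the target half-life of 3.70 h by step 4 alone, with substrate held at its charge, is shorter than the run, so the curve bends early towards its level. I expect a top between these flasks, but my reckoning stops here and gives no row.

The forecast goes further, with 0.37 M, 0.44 M, 0.445 M and 0.42 M, and the shape rises, then falls. Its ground is that "High substrate keeps the catalyst parked as intermediates, protecting it".

The simulation gives 0.376 M, 0.446 M, 0.455 M and 0.426 M, and the shape rises, then falls, so the forecast holds on both. In beta at 3.68 h, catalyst intermediate B is made 0.999 times as fast as it is used. In beta at 10.0 h, substrate at 0.273 M gives g = 2.17, and live over free catalyst stands at 2.18. In gamma at 10.0 h, substrate at 1.37 M gives g = 6.89, and live over free catalyst stands at 6.90.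

The rate constants were drawn at random within sensible limits; the result is computed.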